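**Retrosynthetic overview**
1. Target ⇒ acetonide hydrolysis, then Mitsunobu esterification of the C1 alcohol with phloretic acid. No ring is built: the arene arrives intact, and the only rings made are two temporary dioxolanes, formed once in the common intermediate and opened in the last step.
2. C3–C4 ⇒ enantioselective radical conjugate addition of a C4 primary iodide to crotonaldehyde under iminium catalysis (proposed new step, sets C3).
3. C11–C12 ⇒ chelation-controlled addition of a west C12–C24 Grignard reagent to the methyl ketone of the east C4–C11 unit (sets C11).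
4. Both halves ⇒ one intermediate, the acetonide of the syn-diol ketone from an amine-catalysed syn-aldol of hydroxyacetone with (R)-citronellal (sets C9/C10 and C17/C18). In the west copy C=O becomes CH(CH3)C5H11 by methylenation, anti-hydroboration and alkyl–alkyl Suzuki coupling (sets C19); the prenyl ends become C12 and C4 by ozonolysis.
5. (R)-Citronellal ⇒ citral by organocatalytic transfer hydrogenation (first stereocentre; becomes C7 and C15).

Assumption: C1–C24 number the alcohol chain of the target (C1 = CH2O); citral is drawn as geranial although the commercial E/Z mixture is used; catalyst enantiomers are named from the accepted stereochemical models and the antipode would be taken if the observed sense were opposite.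

**Route**

Step 1
Reactants: 1 citral
Product: 2 (R)-citronellal
Conditions: Hantzsch ester (diethyl 2,6-dimethyl-1,4-dihydropyridine-3,5-dicarboxylate, 1.1 equiv), morpholinium salt of (R)-TRIP phosphoric acid (20 mol%), THF, rt
Reagents that add atoms: none
Why: Iminium-ion transfer hydrogenation under asymmetric counteranion-directed catalysis, in which the chiral phosphate paired with the morpholine iminium ion steers hydride to one face of C3 and E/Z equilibration of the iminium ion makes both citral isomers converge on the 3R aldehyde (about 90% ee expected).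

Step 2
Reactants: 2 (R)-citronellal; 3 hydroxyacetone
Product: 4 (3R,4S,6R)-3,4-dihydroxy-6,10-dimethylundec-9-en-2-one
Conditions: 3 (5 equiv), O-tert-butyl-L-threonine (20 mol%), NMP, 4 °C, slow addition of 2
Reagents that add atoms: none
Why: Enamine-catalysed direct syn-aldol with a primary amino acid, in which the hydrogen-bonded Z-enamine of hydroxyacetone reacts through its hydroxylated carbon on the aldehyde face chosen by the catalyst carboxyl group, giving the syn-(3R,4S) diol under catalyst control; the minor C6 epimer from residual (S)-citronellal is a diastereomer and is removed here.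

Step 3
Reactants: 4 (3R,4S,6R)-3,4-dihydroxy-6,10-dimethylundec-9-en-2-one
Product: 5 1-[(4R,5S)-5-[(2R)-2,6-dimethylhept-5-en-1-yl]-2,2-dimethyl-1,3-dioxolan-4-yl]ethan-1-one
Conditions: 2,2-dimethoxypropane, PPTS (cat.), CH2Cl2, rt
Reagents that add atoms: 2,2-dimethoxypropane COC(C)(C)OC
Why: Acid-catalysed transketalisation gives the trans-dioxolane, the thermodynamically favoured acetonide of a syn diol, so the α-centre is safe and the ketone is set up as an α-alkoxy ketone for both halves.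

Step 4
Reactants: 5 1-[(4R,5S)-5-[(2R)-2,6-dimethylhept-5-en-1-yl]-2,2-dimethyl-1,3-dioxolan-4-yl]ethan-1-one
Product: 6 (4S,5S)-4-[(2R)-2,6-dimethylhept-5-en-1-yl]-2,2-dimethyl-5-(prop-1-en-2-yl)-1,3-dioxolane
Conditions: Ph3PCH3Br, KOtBu, THF, 0 °C → rt
Reagents that add atoms: methyltriphenylphosphonium bromide C[P+](c1ccccc1)(c1ccccc1)c1ccccc1.[Br-]
Why: Wittig methylenation of a methyl ketone with the non-stabilised ylide is fast, and the α-centre already sits in the more stable trans-dioxolane so base cannot erode it.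

Step 5
Reactants: 6 (4S,5S)-4-[(2R)-2,6-dimethylhept-5-en-1-yl]-2,2-dimethyl-5-(prop-1-en-2-yl)-1,3-dioxolane; 7 1-bromobutane
Product: 9 (4S,5S)-4-[(2R)-2,6-dimethylhept-5-en-1-yl]-5-[(2S)-heptan-2-yl]-2,2-dimethyl-1,3-dioxolane, via B-alkyl-9-BBN borane 8 (not isolated)
Conditions: 9-BBN (1.3 equiv), THF, 0 °C → rt; then 7 (3 equiv), Pd(OAc)2 (5 mol%), PCy3 (10 mol%), K3PO4·H2O, THF, rt
Reagents that add atoms: none
Why: Still–Barrish-type hydroboration, in which 9-BBN takes only the 1,1-disubstituted alkene and adds anti to the ring C–C bond in the conformer with the allylic hydrogen eclipsing the alkene (C18/C19 anti, 19S), followed by B-alkyl Suzuki–Miyaura coupling of the primary alkylborane with the primary bromide under Pd(OAc)2/PCy3, a system that suppresses β-hydride elimination.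

Step 6
Reactants: 9 (4S,5S)-4-[(2R)-2,6-dimethylhept-5-en-1-yl]-5-[(2S)-heptan-2-yl]-2,2-dimethyl-1,3-dioxolane
Product: 12 (4R)-5-[(4S,5S)-5-[(2S)-heptan-2-yl]-2,2-dimethyl-1,3-dioxolan-4-yl]-4-methylpentan-1-ol, via secondary ozonide 10 (not isolated), via C12 aldehyde 11 (not isolated)
Conditions: O3, CH2Cl2, −78 °C; then NaBH4, MeOH, −78 °C → rt
Reagents that add atoms: ozone [O-][O+]=O
Why: Ozonolysis of the only remaining alkene with reductive work-up gives the C12 primary alcohol, and acetonides are inert to both reagents.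

Step 7
Reactants: 12 (4R)-5-[(4S,5S)-5-[(2S)-heptan-2-yl]-2,2-dimethyl-1,3-dioxolan-4-yl]-4-methylpentan-1-ol
Product: 13 (4S,5S)-4-[(2R)-5-bromo-2-methylpentyl]-5-[(2S)-heptan-2-yl]-2,2-dimethyl-1,3-dioxolane
Conditions: CBr4, PPh3, CH2Cl2, 0 °C
Reagents that add atoms: carbon tetrabromide BrC(Br)(Br)Br
Why: Appel reaction converts the primary alcohol into the bromide by SN2 displacement of the oxyphosphonium under near-neutral conditions that spare the acetonide.

Step 8
Reactants: 13 (4S,5S)-4-[(2R)-5-bromo-2-methylpentyl]-5-[(2S)-heptan-2-yl]-2,2-dimethyl-1,3-dioxolane; 5 1-[(4R,5S)-5-[(2R)-2,6-dimethylhept-5-en-1-yl]-2,2-dimethyl-1,3-dioxolan-4-yl]ethan-1-one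
Product: 15 (6R,8S,9R,10R,14R,16S,17S,18S)-8,9:16,17-di-O-isopropylidene-2,6,10,14,18-pentamethyltricos-2-ene-8,9,10,16,17-pentol, via Grignard reagent 14 (not isolated)
Conditions: 13, Mg, Et2O, 35 °C; then 5, Et2O/CH2Cl2, −78 → −40 °C; aq NH4Cl
Reagents that add atoms: none
Why: Grignard addition under Cram chelation control, in which magnesium bridges the ketone oxygen and the α-oxygen of the dioxolane so that the alkyl group attacks the face opposite the ring C9 substituent and gives the C10/C11-syn tertiary alcohol (11R).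

Step 9
Reactants: 15 (6R,8S,9R,10R,14R,16S,17S,18S)-8,9:16,17-di-O-isopropylidene-2,6,10,14,18-pentamethyltricos-2-ene-8,9,10,16,17-pentol
Product: 18 (4R,6S,7R,8R,12R,14S,15S,16S)-6,7:14,15-di-O-isopropylidene-4,8,12,16-tetramethylhenicosane-1,6,7,8,14,15-hexol, via secondary ozonide 16 (not isolated), via C4 aldehyde 17 (not isolated)
Conditions: O3, CH2Cl2, −78 °C; then NaBH4, MeOH, −78 °C → rt
Reagents that add atoms: ozone [O-][O+]=O
Why: Ozonolysis with reductive work-up unmasks the second prenyl end as the C4 primary alcohol, and the tertiary alcohol and both acetonides are untouched.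

Step 10
Reactants: 18 (4R,6S,7R,8R,12R,14S,15S,16S)-6,7:14,15-di-O-isopropylidene-4,8,12,16-tetramethylhenicosane-1,6,7,8,14,15-hexol
Product: 19 (4R,6S,7R,8R,12R,14S,15S,16S)-1-iodo-6,7:14,15-di-O-isopropylidene-4,8,12,16-tetramethylhenicosane-6,7,8,14,15-pentol
Conditions: I2, PPh3, imidazole, CH2Cl2, 0 °C → rt
Reagents that add atoms: iodine II
Why: Appel-type iodination is selective for the primary alcohol because the tertiary C11 alcohol cannot form a displaceable oxyphosphonium.

Step 11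
Reactants: 19 (4R,6S,7R,8R,12R,14S,15S,16S)-1-iodo-6,7:14,15-di-O-isopropylidene-4,8,12,16-tetramethylhenicosane-6,7,8,14,15-pentol; 20 crotonaldehyde
Product: 22 (3S,7R,9S,10R,11R,15R,17S,18S,19S)-9,10:17,18-di-O-isopropylidene-3,7,11,15,19-pentamethyltetracosane-1,9,10,11,17,18-hexol, via C1 aldehyde 21 (not isolated)
Conditions: 20 (5 equiv), (2S,5S)-5-benzyl-2-tert-butyl-3-methylimidazolidin-4-one·TFA (second-generation MacMillan catalyst, 20 mol%), (TMS)3SiH (1.5 equiv) and 2,6-lutidine (1.2 equiv) by syringe pump, 4CzIPN (2 mol%), DME/H2O 10:1, 450 nm LEDs, −10 °C; then NaBH4, EtOH, 0 °C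
Reagents that add atoms: none
Why: Proposed new method: the silyl radical from (TMS)3SiH abstracts iodine from 19, the nucleophilic primary radical adds to the β-carbon of the crotonaldehyde iminium ion on the face left open by the benzyl group (the face used by carbon nucleophiles, predicted 3S), and the resulting enamine radical cation is quenched by hydrogen transfer from the silane or electron transfer from reduced 4CzIPN, which carries the chain and releases aldehyde 21 on hydrolysis before NaBH4 reduces it in the same pot; the closest known reactions are silane-mediated photochemical Giese additions of alkyl halides and amine-catalysed radical conjugate additions to aryl enals and cyclic enones, neither shown for an unactivated primary alkyl iodide with an aliphatic enal.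

Step 12
Reactants: 22 (3S,7R,9S,10R,11R,15R,17S,18S,19S)-9,10:17,18-di-O-isopropylidene-3,7,11,15,19-pentamethyltetracosane-1,9,10,11,17,18-hexol; 23 phloretic acid
Product: 24 (3S,7R,9S,10R,11R,15R,17S,18S,19S)-11-hydroxy-9,10:17,18-bis(isopropylidenedioxy)-3,7,11,15,19-pentamethyltetracosyl 3-(4-hydroxyphenyl)propanoate
Conditions: PPh3, DIAD, THF, 0 °C → rt
Reagents that add atoms: none
Why: Mitsunobu esterification, in which only the primary alcohol forms the alkoxyphosphonium and the carboxylic acid, far more acidic than the phenol, is the nucleophile, so neither the tertiary alcohol nor the phenol needs protection.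

Step 13
Reactants: 24 (3S,7R,9S,10R,11R,15R,17S,18S,19S)-11-hydroxy-9,10:17,18-bis(isopropylidenedioxy)-3,7,11,15,19-pentamethyltetracosyl 3-(4-hydroxyphenyl)propanoate
Product: 25 (3S,7R,9S,10R,11R,15R,17S,18S,19S)-9,10,11,17,18-pentahydroxy-3,7,11,15,19-pentamethyltetracosyl 3-(4-hydroxyphenyl)propanoate
Conditions: AcOH/H2O/THF 3:1:1, 50 °C
Reagents that add atoms: none
Why: Acid-catalysed acetal hydrolysis frees both diols under conditions that leave the primary alkyl ester and the tertiary alcohol intact and touch no stereocentre.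

**Compound list**
1 | citral, drawn as geranial, (2E)-3,7-dimethylocta-2,6-dienal | O=C/C=C(\C)CCC=C(C)C | starting material
2 | (R)-citronellal, (3R)-3,7-dimethyloct-6-enal | O=CC[C@H](C)CCC=C(C)C | intermediate
3 | hydroxyacetone, 1-hydroxypropan-2-one | CC(=O)CO | starting material
4 | (3R,4S,6R)-3,4-dihydroxy-6,10-dimethylundec-9-en-2-one | CC(=O)[C@H](O)[C@@H](O)C[C@H](C)CCC=C(C)C | intermediate
5 | 1-[(4R,5S)-5-[(2R)-2,6-dimethylhept-5-en-1-yl]-2,2-dimethyl-1,3-dioxolan-4-yl]ethan-1-one | CC(=O)[C@@H]1OC(C)(C)O[C@H]1C[C@H](C)CCC=C(C)C | intermediate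
6 | (4S,5S)-4-[(2R)-2,6-dimethylhept-5-en-1-yl]-2,2-dimethyl-5-(prop-1-en-2-yl)-1,3-dioxolane | C=C(C)[C@@H]1OC(C)(C)O[C@H]1C[C@H](C)CCC=C(C)C | intermediate
7 | 1-bromobutane | CCCCBr | starting material
8 | 9-[(2S)-2-[(4S,5S)-5-[(2R)-2,6-dimethylhept-5-en-1-yl]-2,2-dimethyl-1,3-dioxolan-4-yl]propyl]-9-borabicyclo[3.3.1]nonane | B1(C[C@H](C)[C@@H]2OC(C)(C)O[C@H]2C[C@H](C)CCC=C(C)C)C2CCCC1CCC2 | intermediate
9 | (4S,5S)-4-[(2R)-2,6-dimethylhept-5-en-1-yl]-5-[(2S)-heptan-2-yl]-2,2-dimethyl-1,3-dioxolane | CCCCC[C@H](C)[C@@H]1OC(C)(C)O[C@H]1C[C@H](C)CCC=C(C)C | intermediate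
10 | secondary ozonide of 9: 5-[(3R)-4-[(4S,5S)-5-[(2S)-heptan-2-yl]-2,2-dimethyl-1,3-dioxolan-4-yl]-3-methylbutyl]-3,3-dimethyl-1,2,4-trioxolane (epimers at the trioxolane CH) | CCCCC[C@H](C)[C@@H]1OC(C)(C)O[C@H]1C[C@H](C)CCC1OOC(C)(C)O1 | intermediate
11 | (4R)-5-[(4S,5S)-5-[(2S)-heptan-2-yl]-2,2-dimethyl-1,3-dioxolan-4-yl]-4-methylpentanal | CCCCC[C@H](C)[C@@H]1OC(C)(C)O[C@H]1C[C@H](C)CCC=O | intermediate
12 | (4R)-5-[(4S,5S)-5-[(2S)-heptan-2-yl]-2,2-dimethyl-1,3-dioxolan-4-yl]-4-methylpentan-1-ol | CCCCC[C@H](C)[C@@H]1OC(C)(C)O[C@H]1C[C@H](C)CCCO | intermediate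
13 | (4S,5S)-4-[(2R)-5-bromo-2-methylpentyl]-5-[(2S)-heptan-2-yl]-2,2-dimethyl-1,3-dioxolane | CCCCC[C@H](C)[C@@H]1OC(C)(C)O[C@H]1C[C@H](C)CCCBr | intermediate
14 | [(4R)-5-[(4S,5S)-5-[(2S)-heptan-2-yl]-2,2-dimethyl-1,3-dioxolan-4-yl]-4-methylpentyl]magnesium bromide | CCCCC[C@H](C)[C@@H]1OC(C)(C)O[C@H]1C[C@H](C)CCC[Mg]Br | intermediate
15 | (6R,8S,9R,10R,14R,16S,17S,18S)-8,9:16,17-di-O-isopropylidene-2,6,10,14,18-pentamethyltricos-2-ene-8,9,10,16,17-pentol | CCCCC[C@H](C)[C@@H]1OC(C)(C)O[C@H]1C[C@H](C)CCC[C@@](C)(O)[C@@H]1OC(C)(C)O[C@H]1C[C@H](C)CCC=C(C)C | intermediate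
16 | secondary ozonide of 15: the 2-methylprop-1-enyl end of 15 as a 3,3-dimethyl-1,2,4-trioxolan-5-yl ring (epimers at the ring CH), rest as in 15 | CCCCC[C@H](C)[C@@H]1OC(C)(C)O[C@H]1C[C@H](C)CCC[C@@](C)(O)[C@@H]1OC(C)(C)O[C@H]1C[C@H](C)CCC1OOC(C)(C)O1 | intermediate
17 | (4R,6S,7R,8R,12R,14S,15S,16S)-8-hydroxy-6,7:14,15-bis(isopropylidenedioxy)-4,8,12,16-tetramethylhenicosanal | CCCCC[C@H](C)[C@@H]1OC(C)(C)O[C@H]1C[C@H](C)CCC[C@@](C)(O)[C@@H]1OC(C)(C)O[C@H]1C[C@H](C)CCC=O | intermediate
18 | (4R,6S,7R,8R,12R,14S,15S,16S)-6,7:14,15-di-O-isopropylidene-4,8,12,16-tetramethylhenicosane-1,6,7,8,14,15-hexol | CCCCC[C@H](C)[C@@H]1OC(C)(C)O[C@H]1C[C@H](C)CCC[C@@](C)(O)[C@@H]1OC(C)(C)O[C@H]1C[C@H](C)CCCO | intermediate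
19 | (4R,6S,7R,8R,12R,14S,15S,16S)-1-iodo-6,7:14,15-di-O-isopropylidene-4,8,12,16-tetramethylhenicosane-6,7,8,14,15-pentol | CCCCC[C@H](C)[C@@H]1OC(C)(C)O[C@H]1C[C@H](C)CCC[C@@](C)(O)[C@@H]1OC(C)(C)O[C@H]1C[C@H](C)CCCI | intermediate
20 | crotonaldehyde, (2E)-but-2-enal | C/C=C/C=O | starting material
21 | (3S,7R,9S,10R,11R,15R,17S,18S,19S)-11-hydroxy-9,10:17,18-bis(isopropylidenedioxy)-3,7,11,15,19-pentamethyltetracosanal | CCCCC[C@H](C)[C@@H]1OC(C)(C)O[C@H]1C[C@H](C)CCC[C@@](C)(O)[C@@H]1OC(C)(C)O[C@H]1C[C@H](C)CCC[C@H](C)CC=O | intermediate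
22 | (3S,7R,9S,10R,11R,15R,17S,18S,19S)-9,10:17,18-di-O-isopropylidene-3,7,11,15,19-pentamethyltetracosane-1,9,10,11,17,18-hexol | CCCCC[C@H](C)[C@@H]1OC(C)(C)O[C@H]1C[C@H](C)CCC[C@@](C)(O)[C@@H]1OC(C)(C)O[C@H]1C[C@H](C)CCC[C@H](C)CCO | intermediate
23 | phloretic acid, 3-(4-hydroxyphenyl)propanoic acid | OC(=O)CCc1ccc(O)cc1 | starting material
24 | (3S,7R,9S,10R,11R,15R,17S,18S,19S)-11-hydroxy-9,10:17,18-bis(isopropylidenedioxy)-3,7,11,15,19-pentamethyltetracosyl 3-(4-hydroxyphenyl)propanoate | CCCCC[C@H](C)[C@@H]1OC(C)(C)O[C@H]1C[C@H](C)CCC[C@@](C)(O)[C@@H]1OC(C)(C)O[C@H]1C[C@H](C)CCC[C@H](C)CCOC(=O)CCc1ccc(O)cc1 | intermediate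
25 | (3S,7R,9S,10R,11R,15R,17S,18S,19S)-9,10,11,17,18-pentahydroxy-3,7,11,15,19-pentamethyltetracosyl 3-(4-hydroxyphenyl)propanoate (CNP0234982.1) | CCCCC[C@H](C)[C@H](O)[C@@H](O)C[C@H](C)CCC[C@@](C)(O)[C@H](O)[C@@H](O)C[C@H](C)CCC[C@H](C)CCOC(=O)CCc1ccc(O)cc1 | target

**Step count and risks**

Total steps: 13. Longest linear sequence: 13 (steps 1–13 from citral; compound 5 is used twice, once as precursor of the west half and once as the electrophile in step 8).

Steps most likely to fail:

Step 11 (proposed radical conjugate addition). Risks are reduction of the radical by the silane before it adds, racemic addition to free crotonaldehyde, and C3 epimers that are hard to separate. The fallback uses known reactions and sets out from 19. NaNO2 in DMF converts the iodide into the primary nitroalkane F1. Amine-catalysed Michael addition of F1 to crotonaldehyde (diphenylprolinol trimethylsilyl ether of the configuration that gives the target C3 centre, LiOAc, CH2Cl2/MeOH) followed by NaBH4 gives the nitro alcohol F2, as epimers at the nitro-bearing carbon only. Bu3SnH/AIBN in toluene at 110 °C then removes the nitro group, and the sequence comes back to the route at 22.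

Step 2 (syn-aldol on an α-unbranched aldehyde). Risks are self-aldolisation of citronellal and modest syn/anti ratio. The fallback sets out from 2. A Mukaiyama aldol of 2 with (Z)-2-(tert-butyldimethylsilyloxy)-1-(ethylthio)-1-(trimethylsilyloxy)ethene, promoted by Sn(OTf)2, a proline-derived chiral diamine and Bu2Sn(OAc)2 in CH2Cl2 at −78 °C, gives the syn silyloxy hydroxy thioester F3. HF·pyridine and then 2,2-dimethoxypropane/PPTS give the acetonide thioester F4. Me2CuLi converts the thioester into the methyl ketone, and the sequence comes back to the route at 5.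

Step 5 (hydroboration and alkyl–alkyl Suzuki coupling). The risk is slow transmetallation of the β-branched alkylborane. The fallback sets out from 6. The same 9-BBN hydroboration followed by NaOH/H2O2 gives the primary alcohol F5. TsCl/pyridine gives the tosylate F6. n-Bu2CuLi in Et2O at −20 °C displaces the tosylate, and the sequence comes back to the route at 9.

Further compounds
F1 | step 11 | (4R,6S,7R,8R,12R,14S,15S,16S)-6,7:14,15-di-O-isopropylidene-4,8,12,16-tetramethyl-1-nitrohenicosane-6,7,8,14,15-pentol | CCCCC[C@H](C)[C@@H]1OC(C)(C)O[C@H]1C[C@H](C)CCC[C@@](C)(O)[C@@H]1OC(C)(C)O[C@H]1C[C@H](C)CCC[N+](=O)[O-]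
F2 | step 11 | (3R,4RS,7R,9S,10R,11R,15R,17S,18S,19S)-9,10:17,18-di-O-isopropylidene-3,7,11,15,19-pentamethyl-4-nitrotetracosane-1,9,10,11,17,18-hexol | CCCCC[C@H](C)[C@@H]1OC(C)(C)O[C@H]1C[C@H](C)CCC[C@@](C)(O)[C@@H]1OC(C)(C)O[C@H]1C[C@H](C)CCC([N+](=O)[O-])[C@H](C)CCO
F3 | step 2 | S-ethyl (2R,3S,5R)-2-[(tert-butyldimethylsilyl)oxy]-3-hydroxy-5,9-dimethyldec-8-enethioate | CCSC(=O)[C@H](O[Si](C)(C)C(C)(C)C)[C@@H](O)C[C@H](C)CCC=C(C)C
F4 | step 2 | S-ethyl (4R,5S)-5-[(2R)-2,6-dimethylhept-5-en-1-yl]-2,2-dimethyl-1,3-dioxolane-4-carbothioate | CCSC(=O)[C@@H]1OC(C)(C)O[C@H]1C[C@H](C)CCC=C(C)C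
F5 | step 5 | (2S)-2-[(4S,5S)-5-[(2R)-2,6-dimethylhept-5-en-1-yl]-2,2-dimethyl-1,3-dioxolan-4-yl]propan-1-ol | OC[C@H](C)[C@@H]1OC(C)(C)O[C@H]1C[C@H](C)CCC=C(C)C
F6 | step 5 | (2S)-2-[(4S,5S)-5-[(2R)-2,6-dimethylhept-5-en-1-yl]-2,2-dimethyl-1,3-dioxolan-4-yl]propyl 4-methylbenzenesulfonate | Cc1ccc(cc1)S(=O)(=O)OC[C@H](C)[C@@H]1OC(C)(C)O[C@H]1C[C@H](C)CCC=C(C)C
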